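The data stem from a simulated flask with constants of no real substance.

The quick number comes from 70 °C and 2.0 min: follow one molecule of starting complex and ask for its chances at the fork after its first exchange.

| setting | blue | green | ochre | epsilon | eta | alpha | zeta | gamma |
|---|---|---|---|---|---|---|---|---|
| starting complex | 0.025 M | 0.013 M | 0.050 M | 0.025 M (fed, over 50 s) | 0.025 M (fed, over 50 s) | 0.025 M | 0.025 M (fed, over 12 s) | 0.025 M |
| incoming ligand | 0.0375 M | 0.0375 M | 0.0375 M | 0.0375 M | 0.0375 M | 0.0375 M (fed, over 50 s) | 0.0375 M | 0.0375 M |
| leaving ligand | 0.025 M | 0.025 M | 0.025 M | 0.0250 M | 0.0250 M | 0.0250 M | 0.0250 M | 0.0250 M |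
| temperature | 55 °C | 70 °C | 55 °C |  | 70 °C | 70 °C | 70 °C |  |
| remark | run made earlier | run made earlier | run made earlier | the addition at 40 °C, then warmed to 70 °C; the feed brings no volume worth counting | all else is in the flask from the start; the feed brings no volume worth counting | all else is in the flask from the start; the feed brings no volume worth counting | all else is in the flask from the start; the feed brings no volume worth counting | everything together at the start at 40 °C, warmed to 70 °C at 50 s |
| time |  |  |  | 2.0 min | 2.0 min | 2.0 min | 2.0 min | 2.0 min |

blue run (percent of the starting complex charged)

| time / min | complex with one exchanged / % | starting complex / % |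
|---|---|---|
| 0.667 | 18.3 | 78.2 |
| 1.33 | 27.4 | 63.7 |
| 2.00 | 33.3 | 52.3 |
| 3.00 | 39.2 | 40.9 |

green run (percent of the starting complex charged)

| time / s | complex with one exchanged / % | starting complex / % |
|---|---|---|
| 25.0 | 21.9 | 71.4 |
| 50.0 | 35.2 | 53.4 |
| 80.0 | 45.0 | 38.1 |
| 90.0 | 48.3 | 34.6 |

ochre run (percent of the starting complex charged)

| time / min | complex with one exchanged / % | starting complex / % |
|---|---|---|
| 0.333 | 9.5 | 89.6 |
| 0.667 | 17.6 | 80.0 |
| 1.33 | 25.0 | 68.1 |
| 3.00 | 31.0 | 51.3 |

(each reading ± 0.5 percentage points)

- the earlier runs were read with a standard deviation of 0.5 percentage points
- steps under discussion: starting complex + incoming ligand -> leaving ligand + complex with one exchanged; complex with one exchanged + incoming ligand -> leaving ligand + complex with two exchanged; complex with two exchanged + incoming ligand -> leaving ligand + complex with three exchanged; complex with three exchanged + incoming ligand -> leaving ligand + complex with four exchanged; complex with one exchanged <-> isomer of the product; incoming ligand -> decomposition product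

- the best flask by amount of complex with one exchanged, in percent of the starting complex charged; "all alike" if 1.5 percentage points covers them all (epsilon / eta / alpha / zeta / gamma / all alike)
- amount of complex with one exchanged at the end, in percent of the starting complex charged, epsilon
- amount of complex with one exchanged at the end, in percent of the starting complex charged, eta
- amount of complex with one exchanged at the end, in percent of the starting complex charged, alpha
- amount of complex with one exchanged at the end, in percent of the starting complex charged, zeta
- amount of complex with one exchanged at the end, in percent of the starting complex charged, gamma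

The green run at 90.0 s finds 73.9% of reacted starting complex standing as complex with one exchanged. This is the keep share, c(complex with one exchanged) / (charge − c(starting complex)), the selectivity on conversion. The hunch that second exchange bleeds the product finds little in that run, where the share reads 76.6% at 25.0 s and the starting complex left falls from 71.4% to 34.6%. The gap is read here as isomer of the product, already formed at the first reading.

The hunch that the slow feed wins therefore meets a cost. Material fed at a steady rate loses on average half of its feed time, so zeta has on average 114 s of reaction against 95.0 s for eta. Alpha, fed ligand over the same time, is taken on eta's clock.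

Green reads 21.9 /M/min for the first exchange, first order in each partner. Integrating over those average times, as for a charge present from the start, estimates 32.8% of starting complex left in zeta and 38.1% in eta. The keep share turns these into 49.7% and 45.7%. Epsilon and gamma sit at 40 °C, colder than eta's 70 °C, through the first 50 s, so they should fall below eta.

The forecast names zeta, with 40.9%, 45.6%, 45.7%, 49.7% and 42.2% for epsilon, eta, alpha, zeta and gamma. Its ground is “only conversion matters, with isomer equilibrated at the end”. It rests on the same fork, so its nearness to this reckoning checks nothing.

The flasks give zeta as best, with 40.2%, 44.4%, 44.5%, 48.1% and 41.5% in the same order.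

    starting complex + incoming ligand → leaving ligand + complex with one exchanged (k = 0.370 /M/s, Ea = 47.0 kJ/mol)
    complex with one exchanged + incoming ligand → leaving ligand + complex with two exchanged (k = 0.0170 /M/s, Ea = 73.0 kJ/mol)
    complex with two exchanged + incoming ligand → leaving ligand + complex with three exchanged (k = 0.370 /M/s, Ea = 73.0 kJ/mol)
    complex with three exchanged + incoming ligand → leaving ligand + complex with four exchanged (k = 1.80 /M/s, Ea = 40.0 kJ/mol)
    complex with one exchanged ⇌ isomer of the product (K = 0.380, k = 0.0410 /s, Ea = 98.0 kJ/mol, ΔH = −38.0 kJ/mol)
    incoming ligand → decomposition product (k = 9.10 × 10⁻⁶ /s, Ea = 127 kJ/mol)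
    (constants at 70 °C)

Zeta ends at 48.1% with 33% of its starting complex left, and the keep share on that conversion gives 49.5%. In zeta the complex with one exchanged and the isomer of the product relax by that step alone, both ways together, with a half-life of 0.0776 min, short against 2.0 min. The neighbour of zeta charged with 0.043 M of starting complex has 42% of it left at 2.00 min, so the keep share gives 42.9%. That neighbour holds 41.8% of complex with one exchanged.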